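The constants that the two runs offer before any mechanism is named are a rate of decay and a ceiling, and the ceiling carries this flask: the Q ceiling, the highest [Q] reached, counted per litre and not per L charged, read at Sunday's peak as 0.0405 M.

| flask | L | J | remark | time |
|---|---|---|---|---|
| Sunday's | 0.30 M | 0.33 M | the very flask that is asked about, followed so far |  |
| Tuesday's | 0.15 M | 0.33 M | run made earlier |  |
| flask | 0.30 M | 0.330 M |  | 5.0 d |

Sunday's run (percent of the L charged)

| time / h | Q / % | L / % |
|---|---|---|
| 0.667 | 5.4 | 93.1 |
| 2.00 | 12.8 | 80.1 |
| 3.00 | 13.5 | 71.5 |
| 5.00 | 12.8 | 59.0 |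
| 8.00 | 11.7 | 49.0 |
| 10.0 | 11.1 | 45.2 |

Tuesday's run (percent of the L charged)

| time / d | Q / % | L / % |
|---|---|---|
| 0.625 | 19.1 | 0 |
| 1.25 | 12.9 | 0.4 |
| 1.67 | 10.6 | 0.1 |
| 2.50 | 9.1 | 0.3 |
| 3.00 | 9.0 | 0 |
| 4.00 | 8.5 | 0.3 |

(each reading ± 0.3 percentage points)

- as a solid, counted per litre of solution: L
- at the start none of L is in solution

- the best time, 5.0 d at the latest, for Q
- the amount of Q, in percent of the L charged, at that time
- earliest time at which at least nineteen twentieths of that best amount are there, in d
- latest time at which they still are, in d

Up to Sunday's peak the making of Q outruns its loss, after it the loss leads, and neither run shows the comparison turning back: Sunday's Q sinks to 11.1% by 10.0 h, and Tuesday's to 8.5% by 4.00 d.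

A second way to the ceiling comes from Tuesday's run, which holds the same J and half of Sunday's L. Its peak was never caught, but its first two readings, taken above its last one, give a decay rate of 1.41 /d, and carried back to Sunday's peak time they give 0.0449 M.

At the same J the two ways agree that the ceiling is a matter of litres, and they part by 0.00440 M. Sunday's number is one reading with a scatter of 0.3 percentage points, whereas Tuesday's rests on a difference of 4.4 points and is stretched by a factor of 2.02, so Tuesday's is the way that cheats. The reckoning therefore commits to Sunday's peak in this flask, about 13.5% near 0.125 d. The reckoned window runs from about 0.0833 d to 0.208 d, where Sunday's readings stand at 94.8% of the peak reading.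

The forecast differs: it says 25% at 5 d, with a window from 4.7 d to 5 d, holding that Sunday's peak “is not the real maximum”.

The flask gives 13.6% at 0.114 d, with a window from 0.0828 d to 0.192 d.

    L ⇌ D, rate k1*(cs1 - [D]) while solid is left; crystals form when [D] > cs1 (solubility = 0.140 M, k = 0.230 /h)
    Q ⇌ G (K = 2.70, k = 0.0340 /h)
    J → Z (k = 1.50 /h)
    D + J → Q (k = 58.0 /M/h)

That best amount in this flask is 0.0408 M against the ceiling of 0.0405 M, with J down to 0.193% of its charge at that moment and Z at 0.286 M. The neighbouring flask, charged with 0.75 M of L and the same J, gets 5.40% of its L from the same ceiling, and it gives 5.43%. There J, the limiting reagent, is the first charge to run out, with 0% left unbound at the end, while 94% of the charged L is still there, solid or dissolved.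

Readings and results are calculated on assumed constants; noise was put on by code.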